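## Numbering of the compounds

1 1,2,4,5-tetramethoxybenzene · 2 aryllithium from 1 · 3 dimethyl arylboronate · 4 2,3,5,6-tetramethoxyphenol · 5 chloroacetyl chloride · 6 tetramethoxy chloroketone · 7 2,4-dihydroxy chloroketone · 8 6-hydroxybenzofuranone · 9 6-benzyloxybenzofuranone · 10 4-bromo-1,2-dimethoxybenzene · 11 2-arylbenzofuranone · 12 silyl enol ether (3-silyloxy-2-arylbenzofuran) · 13 chloroform · 14 gem-dichlorocyclopropane · 15 4-silyloxybenzopyrylium chloride · 16 3-chloroflavone · 17 target.

## Analysis of the target

Compound 17 (C20H20O8) is a flavone: a 4H-chromen-4-one (rings A and C) with a 3,4-dimethoxyphenyl group (ring B) on C2. Ring A is fully substituted, with methoxy groups on C5, C6 and C8, the only free hydroxyl on C7, and C4a/C8a as fusion atoms. There is no stereocentre, so the problem is purely one of regiochemistry: of the six ring-bound oxygen substituents, exactly one (O7) must remain unmethylated. The sensitive points are the C5 methoxy group, which Lewis acids cleave easily because it chelates with the C4 carbonyl; the acidic 7-OH; the oxidizable electron-rich rings; and the C2=C3 bond, which can be over-reduced. The difficulty lies in the hexasubstituted ring A: the acyl carbon C4a and the ring oxygen on C8a are both flanked by methoxy groups, so any closure of ring C takes place in a crowded environment. Two features are used. First, O7 is para to C4a and flanked by the C6 and C8 methoxy groups, so ring A maps onto the mirror-symmetric 2,3,5,6-tetramethoxyphenol. Second, and central to the plan, ring C differs from the furanone ring of a 2-arylbenzofuran-3(2H)-one only by C3, the CH carbon between C2 and C4, so C3 can be inserted last as a one-carbon unit.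

## Retrosynthetic reasoning

17 from 16. The C3–H bond and the O7–H bond are traced back to a C3–Cl bond and an O7 benzyl ether. Both are cleaved by the same hydrogenolysis, so the halogen left by the ring expansion and the protecting group cost one step together.

16 from 12 and 13. The bonds C2–C3 and C3–C4 are cut and C3 is removed, which contracts ring C to the furan ring of silyl enol ether 12. This is the disconnection the plan rests on: C3 comes from 13 as a carbene carbon, and the carbonyl at C4 is already present in masked form as the silyloxy carbon. The forward reaction has to add the carbene to the enol-ether double bond only, and then open the cyclopropane across the shared bond with loss of chloride and silicon.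

12 from 11, and 11 from 9 and 10. The Si–O bond is cut to return to ketone 11, whose enol is aromatic, so silylation on oxygen is expected. The C2–aryl bond is then cut to the unsubstituted benzofuranone 9 and aryl bromide 10. This keeps ring B out of the early steps and makes the route convergent. The forward reaction is a ketone α-arylation that must stop at monoarylation.

9 from 8, and 8 from 7. The benzyl ether is cut to the free phenol 8, and the O1–C2 bond of the furanone is cut to the ortho-hydroxy α-chloroketone 7. The forward closure is an intramolecular etherification that only the ortho hydroxyl can reach.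

7 from 4 and 5. The aryl–carbonyl bond is cut, giving phenol 4 and the two-carbon acyl chloride 5. In 4 only one ring position is free, and the two methoxy groups flanking it are equivalent. Acylation there, followed by cleavage of either ortho methoxy group, can therefore give only one product. It places the future O1 next to the carbonyl and leaves the para hydroxyl as the future O7.

4 from 1. The C–O bond of the phenol is cut back to the symmetric arene 1. Both ring hydrogens of 1 lie between two methoxy groups, so metalation followed by oxidation introduces the differentiated oxygen without any selectivity problem.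

## Alternatives that were turned down

Alternative 1: The C2=C3 double bond is disconnected by olefination. The acyl ylide A1, 3-(benzyloxy)-2,4,5-trimethoxy-6-[(triphenyl-λ5-phosphanylidene)acetyl]phenyl 3,4-dimethoxybenzoate, would be heated in toluene. The ylide carbon attacks the neighbouring aryl ester carbonyl, and loss of the phosphorus unit closes ring C to the benzyl-protected flavone A2, which hydrogenolysis would convert into 17.
- For: the ring closure is a known way to chromones, the regiochemistry is fixed by the ester, no halogen has to be removed, and neither palladium coupling nor an air-sensitive enol is involved.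
- Against: ester carbonyls are reluctant Wittig acceptors, and here the ester sits on a phenol oxygen flanked by a methoxy group and the bulky ylide-bearing acyl group. Aroylation of that hindered, chelated phenol may go to the ylide carbon instead. A stoichiometric phosphorus by-product must be separated.
- Comparison: the step count is similar, and on reliability of the ring-forming step this alternative is the stronger one. The chosen route offers instead a convergent C–C union of ring B with a simple bicyclic ketone, and the introduction of C3 at the very end from a one-carbon reagent. That allows isotopic labelling of C3 and leaves a 3-chloro handle in 16 for analogues. It also tests a skeletal one-carbon expansion that the Wittig route does not.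

Alternative 2: Ring A itself is disconnected. Heating 3-(benzyloxy)-2,4-dimethoxycyclobut-2-en-1-one A3 with methoxyethyne A4 would open the cyclobutenone to a vinylketene, add the alkyne, and pass through a four-electron opening and a six-electron closure. This forms C8a–C4a, C5–C6 and C8–C8a and gives 3-(benzyloxy)-2,4,5-trimethoxyphenol A5.
- For: the pericyclic cascade places all five oxygens unambiguously, O7 arrives already differentiated, and the free hydroxyl of A5 is positioned to direct the ortho acylation that must follow. On certainty of the ring A substitution pattern it is at least as good as the chosen route, which relies on a selective demethylation.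
- Against: A3 needs several steps from a squaric acid derivative, and A4 is volatile and prone to polymerize. The cascade makes only ring A, so ortho-acylation of the hindered phenol A5 and a full flavone annulation still lie ahead, and the sequence becomes clearly longer.
- Comparison: the chosen route obtains the same ring A pattern from commercial 1 in two steps, because the symmetry of 4 does the work of the cascade. It then spends its steps on ring C.

Alternative 3: The O1–C8a bond is disconnected. The symmetric diketone A6, 1-[4-(benzyloxy)-2,6-dibromo-3,5-dimethoxyphenyl]-3-(3,4-dimethoxyphenyl)propane-1,3-dione, would be cyclized by a copper-catalysed Ullmann etherification in DMF with a phenanthroline ligand and a carbonate base. The enol oxygen couples with one of the two equivalent C–Br bonds and gives 7-(benzyloxy)-5-bromo-2-(3,4-dimethoxyphenyl)-6,8-dimethoxy-4H-chromen-4-one A7.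
- For: the two bromides are equivalent, so the closure has no regiochemical issue, and copper-mediated enol O-arylation is a precedented way to close ring C. On precedent for the key step it is stronger than the chosen route.
- Against: A7 still carries bromine at C5, which has to be exchanged for methoxy at a hindered peri position next to the carbonyl. Hydrodebromination competes there, and an extra step is needed before debenzylation. A6 also requires a dibrominated benzoyl building block and a Claisen-type condensation, so the sequence is longer.
- Comparison: the chosen route carries every ring A oxygen from the first step and needs no halogen-for-oxygen exchange. It pays for this with an unprecedented key step.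

Key step: step 7

Remark on the chemistry: ketone 11 is written as its keto tautomer although it equilibrates with the 3-hydroxybenzofuran enol. Compound 11 and the transient cyclopropane 14 are racemic, and none of their stereocentres reaches the target.

## Route

Step 1
Reactants: 1 1,2,4,5-tetramethoxybenzene
Product: 4 2,3,5,6-tetramethoxyphenol, via aryllithium 2 (not isolated), via arylboronate 3 (not isolated)
Conditions: n-BuLi, TMEDA, THF, 0 °C to rt; B(OMe)3, −78 °C to rt; AcOH, 30% aq. H2O2, 0 °C to rt
Reagents that add atoms: hydrogen peroxide, OO (oxygen of 4); n-butyllithium, [Li]CCCC (lithium of 2 only); trimethyl borate, COB(OC)OC (dimethoxyboryl group of 3 only)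
Why: Directed ortho-metalation: each ring hydrogen of 1 lies between two methoxy groups and the two positions are equivalent, so monolithiation should be clean. Borylation and peroxide oxidation (aryl migration from boron to oxygen) then give the phenol without touching the ethers.

Step 2
Reactants: 4 2,3,5,6-tetramethoxyphenol; 5 chloroacetyl chloride
Product: 7 2-chloro-1-(2,4-dihydroxy-3,5,6-trimethoxyphenyl)ethan-1-one, via tetramethoxy chloroketone 6 (not isolated)
Conditions: AlCl3 (3.5 equiv), CH2Cl2, 0 °C to rt, then 40 °C; ice/aq. HCl
Reagents that add atoms: none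
Why: Friedel–Crafts acylation at the only free ring position, para to the aluminium phenoxide, gives 6. AlCl3 then cleaves one of the two equivalent methoxy groups ortho to the new carbonyl through a six-membered aluminium chelate. The symmetry of 4 means only one regioisomer can form, and the chelate protects the second ortho methoxy group.

Step 3
Reactants: 7 2-chloro-1-(2,4-dihydroxy-3,5,6-trimethoxyphenyl)ethan-1-one
Product: 8 6-hydroxy-4,5,7-trimethoxy-1-benzofuran-3(2H)-one
Conditions: NaOAc, EtOH, reflux, argon
Reagents that add atoms: none
Why: Intramolecular Williamson etherification (5-exo-tet displacement of the α-chloride by the ortho hydroxyl under acetate buffering), the standard closure of benzofuran-3(2H)-ones. The para hydroxyl cannot reach the chloromethyl carbon, and the weak base keeps intermolecular alkylation slow.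

Step 4
Reactants: 8 6-hydroxy-4,5,7-trimethoxy-1-benzofuran-3(2H)-one
Product: 9 6-(benzyloxy)-4,5,7-trimethoxy-1-benzofuran-3(2H)-one
Conditions: BnBr (1.05 equiv), K2CO3, DMF, rt, argon
Reagents that add atoms: benzyl bromide, BrCc1ccccc1
Why: Williamson O-benzylation. The C6 hydroxyl is a vinylogous acid, far more acidic than the C2 methylene, so carbonate and one equivalent of halide should alkylate oxygen only. Benzyl is chosen because it withstands alkoxide and carbene and is removed in the final hydrogenolysis.

Step 5
Reactants: 9 6-(benzyloxy)-4,5,7-trimethoxy-1-benzofuran-3(2H)-one; 10 4-bromo-1,2-dimethoxybenzene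
Product: 11 6-(benzyloxy)-2-(3,4-dimethoxyphenyl)-4,5,7-trimethoxy-1-benzofuran-3(2H)-one (racemic)
Conditions: Pd(OAc)2 (cat.), P(t-Bu)3·HBF4 (cat.), NaOt-Bu (2.2 equiv), toluene, 60 °C, argon; degassed aq. NH4Cl
Reagents that add atoms: none
Why: Palladium-catalysed α-arylation of a ketone enolate: oxidative addition of 10 to zerovalent palladium, enolate binding and C–C reductive elimination at C2. The product is held as its more stabilized and more hindered enolate, which disfavours a second arylation. The C2 stereocentre is racemic and is erased in step 6.

Step 6
Reactants: 11 6-(benzyloxy)-2-(3,4-dimethoxyphenyl)-4,5,7-trimethoxy-1-benzofuran-3(2H)-one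
Product: 12 {[6-(benzyloxy)-2-(3,4-dimethoxyphenyl)-4,5,7-trimethoxy-1-benzofuran-3-yl]oxy}(tert-butyl)dimethylsilane
Conditions: TBSOTf, Et3N, CH2Cl2, 0 °C, argon
Reagents that add atoms: tert-butyldimethylsilyl trifluoromethanesulfonate, CC(C)(C)[Si](C)(C)OS(=O)(=O)C(F)(F)F
Why: Soft enolization and O-silylation (silyl enol ether formation). Silicon should go to oxygen because this creates the aromatic furan ring, which fixes the C2=C3 enol-ether bond and caps the autoxidizable enol.

Step 7
Reactants: 12 {[6-(benzyloxy)-2-(3,4-dimethoxyphenyl)-4,5,7-trimethoxy-1-benzofuran-3-yl]oxy}(tert-butyl)dimethylsilane; 13 chloroform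
Product: 16 7-(benzyloxy)-3-chloro-2-(3,4-dimethoxyphenyl)-5,6,8-trimethoxy-4H-chromen-4-one, via dichlorocyclopropane 14 (not isolated), via silyloxybenzopyrylium chloride 15 (not isolated)
Conditions: KOt-Bu (excess, suspended), 13 added slowly, toluene–hexane, −20 °C to rt, argon
Reagents that add atoms: none
Why: Proposed new method: KOt-Bu deprotonates 13 and α-elimination of chloride releases singlet dichlorocarbene, an electrophile that should add in a concerted [2+1] manner to the C2=C3 enol-ether bond of 12, the most electron-rich π bond of the molecule because it carries both the ring oxygen and the silyloxy group, to give cyclopropane 14. In 14 both carbons next to the CCl2 carbon bear an oxygen donor, so ionization of the chloride lying over the five-membered ring with disrotatory two-electron opening of the former C2–C3 bond (the ring atoms turning inward, as a fused ring requires) should be spontaneous and give the 4-silyloxybenzopyrylium salt 15. Chloride then takes the silyl group from oxygen, leaving the C4 carbonyl and the C2=C3 bond with chlorine on C3, that is 16. Ring C is therefore not closed by a cyclization but arises by one-carbon expansion of the furan ring (cheletropic cyclopropanation followed by electrocyclic cyclopropyl-to-allyl cation opening), the new bonds being C2–C3 and C3–C4. The closest known reactions are the dihalocarbene ring expansion of cyclic silyl enol ethers to 2-halo-enones and the Ciamician–Dennstedt expansion of indoles and benzofurans; a 3-silyloxy-2-arylbenzofuran has not been used in this way, which is why the step is a proposal. No stereocentre remains in 16, and the two of racemic 14 are destroyed on opening. The selectivity needed is for the enol ether over the two alkoxyarenes, the benzylic C–H bonds and the Si–O bond: the first follows from the nucleophilicity of the doubly oxygenated alkene, and attack of alkoxide at silicon is limited by the bulk of the silyl group, the poorly solvating medium, the low temperature and the slow addition of 13. Oxygen is excluded because any desilylated material would autoxidize.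

Step 8
Reactants: 16 7-(benzyloxy)-3-chloro-2-(3,4-dimethoxyphenyl)-5,6,8-trimethoxy-4H-chromen-4-one
Product: 17 2-(3,4-dimethoxyphenyl)-7-hydroxy-5,6,8-trimethoxy-4H-chromen-4-one
Conditions: H2 (1 atm), 10% Pd/C, NaOAc, MeOH–EtOAc, rt
Reagents that add atoms: none
Why: Heterogeneous hydrogenolysis: the C3–Cl bond of the α-chloroenone and the benzylic C–O bond are both cleaved on palladium, with acetate taking up the HCl. Acetate is used and not an amine because amines can slow O-debenzylation on palladium. The conjugated, aryl-substituted C2=C3 bond of a flavone normally survives at atmospheric pressure.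

## Compound list

1 | 1,2,4,5-tetramethoxybenzene | COc1cc(OC)c(OC)cc1OC | starting material
2 | (2,3,5,6-tetramethoxyphenyl)lithium | [Li]c1c(OC)c(OC)cc(OC)c1OC | intermediate (not isolated)
3 | dimethyl (2,3,5,6-tetramethoxyphenyl)boronate | COB(OC)c1c(OC)c(OC)cc(OC)c1OC | intermediate (not isolated)
4 | 2,3,5,6-tetramethoxyphenol | Oc1c(OC)c(OC)cc(OC)c1OC | intermediate
5 | chloroacetyl chloride | ClCC(Cl)=O | starting material
6 | 2-chloro-1-(4-hydroxy-2,3,5,6-tetramethoxyphenyl)ethan-1-one | O=C(CCl)c1c(OC)c(OC)c(O)c(OC)c1OC | intermediate (not isolated)
7 | 2-chloro-1-(2,4-dihydroxy-3,5,6-trimethoxyphenyl)ethan-1-one | O=C(CCl)c1c(O)c(OC)c(O)c(OC)c1OC | intermediate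
8 | 6-hydroxy-4,5,7-trimethoxy-1-benzofuran-3(2H)-one | O=C1COc2c(OC)c(O)c(OC)c(OC)c21 | intermediate
9 | 6-(benzyloxy)-4,5,7-trimethoxy-1-benzofuran-3(2H)-one | O=C1COc2c(OC)c(OCc3ccccc3)c(OC)c(OC)c21 | intermediate
10 | 4-bromo-1,2-dimethoxybenzene | COc1ccc(Br)cc1OC | starting material
11 | 6-(benzyloxy)-2-(3,4-dimethoxyphenyl)-4,5,7-trimethoxy-1-benzofuran-3(2H)-one (racemic at C2) | COc1ccc(C2Oc3c(OC)c(OCc4ccccc4)c(OC)c(OC)c3C2=O)cc1OC | intermediate
12 | {[6-(benzyloxy)-2-(3,4-dimethoxyphenyl)-4,5,7-trimethoxy-1-benzofuran-3-yl]oxy}(tert-butyl)dimethylsilane | COc1ccc(-c2oc3c(OC)c(OCc4ccccc4)c(OC)c(OC)c3c2O[Si](C)(C)C(C)(C)C)cc1OC | intermediate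
13 | chloroform | ClC(Cl)Cl | starting material
14 | {[4-(benzyloxy)-1,1-dichloro-1a-(3,4-dimethoxyphenyl)-3,5,6-trimethoxy-1,1a-dihydro-6bH-cyclopropa[b][1]benzofuran-6b-yl]oxy}(tert-butyl)dimethylsilane (racemic, ring fusion necessarily cis) | COc1ccc(C23Oc4c(OC)c(OCc5ccccc5)c(OC)c(OC)c4C2(O[Si](C)(C)C(C)(C)C)C3(Cl)Cl)cc1OC | intermediate (not isolated)
15 | 7-(benzyloxy)-4-{[tert-butyl(dimethyl)silyl]oxy}-3-chloro-2-(3,4-dimethoxyphenyl)-5,6,8-trimethoxychromenylium chloride | COc1ccc(-c2[o+]c3c(OC)c(OCc4ccccc4)c(OC)c(OC)c3c(O[Si](C)(C)C(C)(C)C)c2Cl)cc1OC.[Cl-] | intermediate (not isolated)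
16 | 7-(benzyloxy)-3-chloro-2-(3,4-dimethoxyphenyl)-5,6,8-trimethoxy-4H-chromen-4-one | COc1ccc(-c2oc3c(OC)c(OCc4ccccc4)c(OC)c(OC)c3c(=O)c2Cl)cc1OC | intermediate
17 | 2-(3,4-dimethoxyphenyl)-7-hydroxy-5,6,8-trimethoxy-4H-chromen-4-one | COc1ccc(-c2cc(=O)c3c(OC)c(OC)c(O)c(OC)c3o2)cc1OC | target

## Step count and least certain steps

Total step count: 8. Longest linear sequence: 8 steps (1 to 17); compounds 5, 10 and 13 enter as purchased reagents.

Step 7 (key step, proposed new method). The most likely failure is loss of the silyl group to alkoxide before the carbene arrives. The freed enolate can then be dichloromethylated at C2 or oxidized, and the carbene is consumed by alkoxide. Carbene insertion into the benzylic C–H bonds is a lesser concern.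
Fallback, known chemistry only, from 7 to 17:
- Zinc dust in acetic acid removes the α-chlorine of 7 and gives 1-(2,4-dihydroxy-3,5,6-trimethoxyphenyl)ethan-1-one F1.
- Claisen–Schmidt condensation of F1 with 3,4-dimethoxybenzaldehyde (KOH, EtOH, rt) gives (E)-1-(2,4-dihydroxy-3,5,6-trimethoxyphenyl)-3-(3,4-dimethoxyphenyl)prop-2-en-1-one F2.
- Oxidative cyclization of F2 with catalytic I2 in DMSO at about 120 °C closes ring C through the only ortho hydroxyl and returns to the route at 17. No benzyl group is needed on this path.

Step 5. A second arylation at C2, base-induced self-condensation of 9 before it is fully enolized, and autoxidation of the enolate of 11 during work-up are the likely problems.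
Fallback, from 4 to 11, in which the aryl–C2 bond is brought in with the acyl unit:
- Friedel–Crafts acylation of 4 with (3,4-dimethoxyphenyl)acetyl chloride and AlCl3 in CH2Cl2 gives 2-(3,4-dimethoxyphenyl)-1-(4-hydroxy-2,3,5,6-tetramethoxyphenyl)ethan-1-one F3.
- F3 loses one ortho methyl group in the same flask and gives 1-(2,4-dihydroxy-3,5,6-trimethoxyphenyl)-2-(3,4-dimethoxyphenyl)ethan-1-one F4.
- Selective benzylation of the non-chelated para hydroxyl (BnBr, K2CO3, acetone) gives 1-[4-(benzyloxy)-2-hydroxy-3,5,6-trimethoxyphenyl]-2-(3,4-dimethoxyphenyl)ethan-1-one F5.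
- α-Bromination at the benzylic ketone position with phenyltrimethylammonium tribromide in THF gives 1-[4-(benzyloxy)-2-hydroxy-3,5,6-trimethoxyphenyl]-2-bromo-2-(3,4-dimethoxyphenyl)ethan-1-one F6.
- NaOAc in ethanol cyclizes F6 to 11.

Step 2. Acylation may go to the phenol oxygen and not to the ring, and further methyl groups next to the aluminium phenoxide may be lost on prolonged contact with AlCl3.
Fallback, from 4 to 7, separating acylation from demethylation:
- Protection of 4 (chloromethyl methyl ether, i-Pr2NEt) gives 1,2,4,5-tetramethoxy-3-(methoxymethoxy)benzene F7.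
- n-BuLi lithiates the last ring position, which again lies between two methoxy groups, to [4-(methoxymethoxy)-2,3,5,6-tetramethoxyphenyl]lithium F8.
- Acylation of F8 with 2-chloro-N-methoxy-N-methylacetamide at −78 °C gives 2-chloro-1-[4-(methoxymethoxy)-2,3,5,6-tetramethoxyphenyl]ethan-1-one F9.
- BCl3 in CH2Cl2 at −20 °C removes the acetal and one chelated ortho methyl group and gives 7.

Step 8. Hydrogenolysis may stop after only one of the two cleavages, or saturation of the C2=C3 bond may compete once the chlorine is gone.
Fallback, from 16 to 17, with the two cleavages done by different mechanisms: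
- Acidolysis of the benzyl ether with trifluoroacetic acid and pentamethylbenzene as cation scavenger gives 3-chloro-2-(3,4-dimethoxyphenyl)-7-hydroxy-5,6,8-trimethoxy-4H-chromen-4-one F10.
- Hydrodechlorination of F10 with H2, Pd/C and Et3N in methanol gives 17. The amine can be used here as a rate-enhancing base because no benzyl ether is left.

## Further compounds

F1 | step 7 | 1-(2,4-dihydroxy-3,5,6-trimethoxyphenyl)ethan-1-one | CC(=O)c1c(O)c(OC)c(O)c(OC)c1OC
F2 | step 7 | (E)-1-(2,4-dihydroxy-3,5,6-trimethoxyphenyl)-3-(3,4-dimethoxyphenyl)prop-2-en-1-one | COc1ccc(/C=C/C(=O)c2c(O)c(OC)c(O)c(OC)c2OC)cc1OC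
F3 | step 5 | 2-(3,4-dimethoxyphenyl)-1-(4-hydroxy-2,3,5,6-tetramethoxyphenyl)ethan-1-one | COc1ccc(CC(=O)c2c(OC)c(OC)c(O)c(OC)c2OC)cc1OC
F4 | step 5 | 1-(2,4-dihydroxy-3,5,6-trimethoxyphenyl)-2-(3,4-dimethoxyphenyl)ethan-1-one | COc1ccc(CC(=O)c2c(O)c(OC)c(O)c(OC)c2OC)cc1OC
F5 | step 5 | 1-[4-(benzyloxy)-2-hydroxy-3,5,6-trimethoxyphenyl]-2-(3,4-dimethoxyphenyl)ethan-1-one | COc1ccc(CC(=O)c2c(O)c(OC)c(OCc3ccccc3)c(OC)c2OC)cc1OC
F6 | step 5 | 1-[4-(benzyloxy)-2-hydroxy-3,5,6-trimethoxyphenyl]-2-bromo-2-(3,4-dimethoxyphenyl)ethan-1-one (racemic) | COc1ccc(C(Br)C(=O)c2c(O)c(OC)c(OCc3ccccc3)c(OC)c2OC)cc1OC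
F7 | step 2 | 1,2,4,5-tetramethoxy-3-(methoxymethoxy)benzene | COCOc1c(OC)c(OC)cc(OC)c1OC
F8 | step 2 | [4-(methoxymethoxy)-2,3,5,6-tetramethoxyphenyl]lithium | [Li]c1c(OC)c(OC)c(OCOC)c(OC)c1OC
F9 | step 2 | 2-chloro-1-[4-(methoxymethoxy)-2,3,5,6-tetramethoxyphenyl]ethan-1-one | O=C(CCl)c1c(OC)c(OC)c(OCOC)c(OC)c1OC
F10 | step 8 | 3-chloro-2-(3,4-dimethoxyphenyl)-7-hydroxy-5,6,8-trimethoxy-4H-chromen-4-one | COc1ccc(-c2oc3c(OC)c(O)c(OC)c(OC)c3c(=O)c2Cl)cc1OC
A1 | alternative 1 | 3-(benzyloxy)-2,4,5-trimethoxy-6-[(triphenyl-λ5-phosphanylidene)acetyl]phenyl 3,4-dimethoxybenzoate | COc1ccc(C(=O)Oc2c(OC)c(OCc3ccccc3)c(OC)c(OC)c2C(=O)C=P(c4ccccc4)(c5ccccc5)c6ccccc6)cc1OC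
A2 | alternative 1 | 7-(benzyloxy)-2-(3,4-dimethoxyphenyl)-5,6,8-trimethoxy-4H-chromen-4-one | COc1ccc(-c2cc(=O)c3c(OC)c(OC)c(OCc4ccccc4)c(OC)c3o2)cc1OC
A3 | alternative 2 | 3-(benzyloxy)-2,4-dimethoxycyclobut-2-en-1-one (racemic) | O=C1C(OC)=C(OCc2ccccc2)C1OC
A4 | alternative 2 | methoxyethyne | C#COC
A5 | alternative 2 | 3-(benzyloxy)-2,4,5-trimethoxyphenol | Oc1cc(OC)c(OC)c(OCc2ccccc2)c1OC
A6 | alternative 3 | 1-[4-(benzyloxy)-2,6-dibromo-3,5-dimethoxyphenyl]-3-(3,4-dimethoxyphenyl)propane-1,3-dione | COc1ccc(C(=O)CC(=O)c2c(Br)c(OC)c(OCc3ccccc3)c(OC)c2Br)cc1OC
A7 | alternative 3 | 7-(benzyloxy)-5-bromo-2-(3,4-dimethoxyphenyl)-6,8-dimethoxy-4H-chromen-4-one | COc1ccc(-c2cc(=O)c3c(Br)c(OC)c(OCc4ccccc4)c(OC)c3o2)cc1OC
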